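In the alder run the partner charge of 0.20 M stood above the left-handed substrate charge of 0.13 M, yet the left-handed product at 3.00 d read just 0.0702 M. We keep a ledger of the partner to see where the remainder may have gone.

the same everywhere: free catalyst 10 mM
- cedar: left-handed substrate 0.20 M; right-handed substrate 0.20 M; partner 0.20 M; the very flask that is asked about, followed so far
- alder: left-handed substrate 0.13 M; right-handed substrate 0.13 M; partner 0.20 M; run made earlier
- flask: left-handed substrate 0.20 M; right-handed substrate 0.20 M; partner 0.200 M; time 8.0 d

| run | time / d | left-handed product / % | left-handed substrate / % |
|---|---|---|---|
| cedar | 0.167 | 7 | 44 |
| cedar | 0.500 | 12 | 38 |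
| cedar | 0.833 | 15 | 33 |
| cedar | 1.25 | 19 | 32 |
| cedar | 2.08 | 21 | 29 |
| cedar | 2.50 | 23 | 29 |
| cedar | 3.00 | 24 | 27 |
| alder | 0.167 | 4 | 48 |
| alder | 0.500 | 15 | 38 |
| alder | 0.833 | 15 | 32 |
| alder | 1.25 | 23 | 27 |
| alder | 2.08 | 22 | 24 |
| alder | 2.50 | 25 | 23 |
| alder | 3.00 | 27 | 27 |

(scatter of a reading: 1.5 percentage points)

- free catalyst is single-handed; left-handed substrate and right-handed substrate are mirror images of each other, charged as a racemate, each of them at the stated concentration
- the reaction counts as stopped when no species that holds the left-handed substrate and right-handed substrate together changes by six tenths of a point or more over the second half of the time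

1. at 8.0 d, what has stopped the reaction, if anything has (it is still moving / no working catalyst is left / the partner has run out first / all of the left-handed substrate has reacted / forward and back rates have come level)
2. amount of left-handed product at 8.0 d, in percent of the left-handed substrate and right-handed substrate together charged
3. amount of left-handed product if the flask were left three thousand times as long, in percent of the left-handed substrate and right-handed substrate together charged

1. Product. In the cedar run at 3.00 d, product 24% and left-handed substrate 27% still account for that substrate's charge, and we assume one partner per product formed.

2. Loss. We suppose that partner also decays by itself. Let L* be the crossing concentration, the level of left-handed substrate at which partner splits evenly between product and decay. Above L*, product takes the larger share; below it, decay does.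

3. Closing. With charges c of left-handed substrate and B of partner, and P of product, the books close when B = P + L* ln(c/(c − P)). We assume that partner is used up by the last reading. Alder then gives L* = 0.167 M; cedar, with 0.0960 M of product, gives 0.159 M.

4. Forecast of our own. Alder's L*, applied to the asked flask, closes at 0.0940 M, or 23.5%. We commit to the partner as what ends the reaction, and to that figure at both asked times.

The forecast gives another answer to the first question: forward and back rates have come level, with 25% (range 23.5% to 28%) at 8.0 d and 25% (range 23.5% to 30%) in the long run. “I favour equilibrium because one K serves both runs.”

The flask gives: the partner has run out first, with 24.1% of left-handed product and 24.1% in the long run.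

    partner + free catalyst + left-handed substrate → free catalyst + left-handed product (k = 15.0 L² mol⁻² h⁻¹)
    partner + free catalyst + right-handed substrate → free catalyst + right-handed product (k = 0.260 L² mol⁻² h⁻¹)
    partner → decomposed reagent (k = 0.0230 h⁻¹)
    free catalyst → spent catalyst (k = 2.40 × 10⁻⁵ h⁻¹)

At 8.00 d the flask holds 0.042% of its partner and 52% of its left-handed substrate. On the neighbouring flask with 0.080 M of partner, the same ledger with L* = 0.167 M closes at 0.0436 M as a first trial and then at 0.0413 M, or 10.3%. That neighbour gives 10.6% of left-handed product, with 0.010% of its partner and 79% of its left-handed substrate left.

(The numbers in the tables were computed for substances that don't exist.)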